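## Structural features

The target is a cis-fused 3,7-dioxabicyclo[3.3.0]octan-2-one. A γ-lactone (C1, C2, O3, C4, C5) and a tetrahydrofuran (C1, C5, C6, O7, C8) share the C1–C5 bond; C4 carries the 4-hydroxy-3,5-dimethoxyphenyl (syringyl) ring and C8 the 3,4-dihydroxyphenyl (catechol) ring. The four stereocentres C8, C1, C5 and C4 are contiguous, (1R,4S,5S,8S) in this numbering. All four ring hydrogens lie on the convex face, so both aryl groups sit on the concave face, the less stable diendo arrangement. The fragile points are the catechol (air oxidation), the benzylic C4–O3 and C8–O7 bonds (each para to a free phenol, so open to quinone-methide ionisation and epimerisation in acid or base), and the C1–H/C8–O7 pair (retro-oxa-Michael opening in base). The difficulty is therefore to place two aryl groups on the hindered face under kinetic control, in one absolute sense, and to unmask three phenols without disturbing those bonds. The feature exploited is the array O3–C4–C5(–C6–O7): C4–C5 is an aldol-type bond between an aryl aldehyde carbon and the β-carbon of a furan whose oxygen is O7, whose α-carbons are C6 and C8, and whose 3-carboxyl carbon is C2. A [2+2] photocycloaddition across the furan C5–C6 bond forms C4–C5 and a temporary O3–C6 bond; the exo-aryl oxetane becomes, once O3 moves from C6 to C2, the aryl group cis to C6.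

## Logic of the disconnections

14 is traced to 13 by cutting three phenolic O–acetyl bonds. With the phenols acylated neither benzylic C–O bond can ionise through a quinone methide and the catechol cannot oxidise, so acid, palladium and hydrogenation steps become usable. The gain is one protecting-group type removed in one operation. The demand is a near-neutral deacylation, since 14 tolerates neither acid nor phenoxide-forming base.

13 is cut at the lactone C2–O3 bond and at one C6–H bond, which reconnects O3 to C6 as the oxetane acetal of 10 and returns C2 to the auxiliary ester. O3 already sits on C4 with the right configuration and only has to change partner: a Lewis acid and a silane turn C6 into the methylene (11), and the freed hydroxyl (12) displaces the auxiliary. The gain is lactone closure, C6 deoxygenation and auxiliary removal in one operation. The demand is ionisation only at the strained C6–O3 bond, with C1–C8 already saturated. If the C1=C8 enol ether were still present, the cation at C6 would be the sigma complex of a furan and would aromatise by loss of the C5 proton, erasing C5. The double bond is therefore removed before the acetal is opened.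

10 is cut at C1–H and C8–H, giving 9. Syn delivery of two hydrogen atoms to the open exo face of the bicycle sets C1 and C8 together and forces the C8 aryl and the C1 ester to the endo side, which no nucleophilic arylation at C8 could do. The gain is two stereocentres from a planar carbon pair. The demand is reduction of a tetrasubstituted enol ether without cleaving the benzylic oxetane C–O bond.

9 is cut at the C8–aryl bond, giving 6 and 8. The arylation is placed on 6 and not on a later bicyclic lactone. In 6 the only competing β-hydrogen sits on C5, a fusion carbon of the four-membered ring, so elimination towards C5 would make a highly strained bridgehead alkene; in a bicyclo[3.3.0] lactone that elimination would be easy and would destroy C5. The gain is a convergent union with a simple aryl bromide. The demand is β-hydride elimination of the C8 hydrogen after face exchange of the palladium enolate.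

6 is cut at C4–C5 and O3–C6, giving 2 and 5. This is the strategic cut: one photochemical step forms the aldol-type bond, the oxetane and three stereocentres from an aldehyde and an aromatic ester. Checked atom by atom, the (1S,5R,6S) exo adduct carries (4S,5S) of 14, so no structure needs correcting; only the order of the later operations is changed. The demand is selectivity for the unsubstituted furan double bond, oxygen to C6, exo aryl, and one furan face.

5 is cut at the ester C–O bond, giving 3 and 4. The auxiliary is bought, not built, and is released again in step 7. The demand is acylation of a hindered secondary alcohol.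

2 is cut at the O–acetyl bond, giving 1. The acyl group keeps the aldehyde photoreactive and later protects C4–O3. The demand is trivial.

8 is cut at two O–acetyl bonds, giving 7. The acetates match the protecting group of 2 and keep the catechol away from palladium. The demand is trivial.

## Other disconnections considered

Alternative 1: The cut removes C2 as carbon monoxide and opens O7–C8, C1–C2 and C2–O3, leading back to the silylated 2-alkynyl-1,3-diol A1, which already holds C4, C5 and the catechol ring. Forward, PdI2/KI under CO and air would cause 5-endo-dig attack of the primary hydroxyl on the alkyne, CO insertion at C1 and capture of the acyl group by the C4 hydroxyl, giving the enol ether lactone A2.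
- In its favour: both rings and the carbonyl carbon appear in one catalytic step. The C8 aryl comes from an alkyne coupling, which is more dependable than the arylation of step 5; here the alternative is the better plan. A2 also needs the convex-face hydrogenation with no strained oxetane nearby, a further advantage.
- Against it: the step creates no stereocentre, so C4 and C5 must be set beforehand in an acyclic sequence with relative and absolute control. Both hydroxyls of A1 are homopropargylic, so the benzylic one can start the cascade and give the constitutional isomer. CO pressure and an oxidising medium meet a benzylic alcohol.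
- Comparison: step economy should be about equal. The chosen plan sets C4 and C5 in one step but carries more risk afterwards.

Alternative 2: The cut is C4–C5 and C2–O3, leading back to the silyloxy enal A3 and the silylated aldehyde A4. Forward, a chiral triazolylidene carbene would turn A3 into a homoenolate that adds through C5 to A4; the alkoxide then acylates on the acyl azolium and gives the cis lactone A5.
- In its favour: it is organocatalytic, needs no photochemistry or auxiliary, and belongs to an established reaction class, whereas step 3 does not. On precedent this alternative is the better one.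
- Against it: A5 lacks C8 and the second ring, so C1–C8, O7–C8 and two stereocentres remain to be made. The silyloxy group is β to the nucleophilic carbon and may be eliminated. Enantio- and cis/trans selectivity in this class is usually moderate.
- Comparison: it forms the same bond with the same cis outcome. Endo placement of the C8 aryl by hydride addition to an oxocarbenium ion is at least as well founded as steps 5 and 6. Step counts are about equal. It is kept as the fallback for step 3.

Alternative 3: The cut is C1–C5 and O7–C6, leading back to the propargylic aroylacetate A6, whose only stereocentre is C4. Forward, Mn(OAc)3 with Cu(OAc)2 would give the C1 radical, 5-exo-dig closure of the lactone, capture of the C6 vinyl radical by the ketone oxygen and oxidative aromatisation to the furanolactone A7.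
- In its favour: the whole skeleton with both aryl rings forms in one step from a readily made ester, so on step economy this alternative is the better one. Its single stereocentre can come from an asymmetric alkynylation.
- Against it: ester-tethered radicals cyclise reluctantly. Closure of a furan by vinyl-radical attack on a carbonyl oxygen is unusual. Most seriously, A7 is an aromatic furan, so C1, C5 and C8 must all be made by forcing hydrogenation next to a lactone C–O bond that is benzylic and furfurylic.
- Comparison: the chosen plan keeps C5 from the photocycloaddition onward and reduces only one enol ether. Mechanistically the two key steps are comparably speculative.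

Key step: step 3

Assumption: the furoate reacts through the Z ester conformer with furan C4–H on the alkoxy side under the phenyl ring, so the auxiliary exposes one face; the auxiliary enantiomer leading to (4S,5S) is chosen by trial.

Step 1
Reactants: 1 syringaldehyde
Product: 2 4-formyl-2,6-dimethoxyphenyl acetate
Conditions: Ac2O, pyridine, DMAP (cat.), CH2Cl2, rt
Reagents that add atoms: acetic anhydride, CC(=O)OC(C)=O
Why: DMAP-catalysed acylation of the phenol; the hindered 2,6-dimethoxyphenol should acetylate cleanly under these standard conditions and the aldehyde is untouched.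

Step 2
Reactants: 3 furan-3-carboxylic acid; 4 8-phenylmenthol
Product: 5 8-phenylmenthyl furan-3-carboxylate
Conditions: DCC, DMAP, CH2Cl2, 0 °C to rt
Reagents that add atoms: none
Why: Steglich esterification; DMAP passes the acyl group of the O-acylisourea to the hindered secondary alcohol, and no stereocentre is touched.

Step 3
Reactants: 2 4-formyl-2,6-dimethoxyphenyl acetate; 5 8-phenylmenthyl furan-3-carboxylate (enantiomer chosen for the ring configuration of 6)
Product: 6 8-phenylmenthyl (1S,5R,6S)-6-(4-acetoxy-3,5-dimethoxyphenyl)-2,7-dioxabicyclo[3.2.0]hept-3-ene-4-carboxylate (cis-fused, aryl exo)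
Conditions: hν (350 nm, Pyrex), 5 (3 equiv, excess recovered), C6H6, 10 °C, Ar
Reagents that add atoms: none
Why: Proposed new method: the n,π* triplet of 2 should add through oxygen to furan C5 (the α-carbon of the double bond without the ester), giving a 1,4-diradical that is benzylic at one end and an ester-conjugated oxyallyl radical at the other, which closes the C–C bond after intersystem crossing; the closest known reaction type is the exo-selective Paternò–Büchi photocycloaddition of aromatic aldehydes to furan and alkylfurans, not yet shown for a furan-3-carboxylate with a chiral ester. The one new ring, the oxetane, closes stepwise (O–C bond first, then radical recombination of the 1,4-diradical), which can only give the cis ring fusion. C5 and C6 of the target numbering are thus set together, C4 follows from the exo preference of the aryl group in the diradical conformer that undergoes spin inversion, and the absolute sense of all three is meant to come from the auxiliary, whose phenyl ring lies over the furan C3–C4 edge in the Z ester and leaves the opposite face open. Site selectivity rests on the ester, which makes the 2,3-bond a vinylogous carbonate and a poor partner for the electrophilic oxygen; regioselectivity rests on diradical stability; the acetyl group keeps the aldehyde triplet n,π* in character. Facial selectivity is the unproven part and is made less critical by design, because the two exo diastereomers differ in the auxiliary and should be separable at 6 by crystallisation or chromatography.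

Step 4
Reactants: 7 4-bromobenzene-1,2-diol
Product: 8 4-bromo-1,2-phenylene diacetate
Conditions: Ac2O, pyridine, DMAP (cat.), CH2Cl2, rt
Reagents that add atoms: acetic anhydride, CC(=O)OC(C)=O
Why: Acylation of both phenols; the acetates keep the catechol from binding palladium and from oxidation, and leave with the third acetate in step 8.

Step 5
Reactants: 6 exo-aryl oxetane ester; 8 4-bromo-1,2-phenylene diacetate
Product: 9 8-phenylmenthyl (1R,5R,6S)-6-(4-acetoxy-3,5-dimethoxyphenyl)-3-(3,4-diacetoxyphenyl)-2,7-dioxabicyclo[3.2.0]hept-3-ene-4-carboxylate
Conditions: Pd(OAc)2 (5 mol%), P(t-Bu)3·HBF4 (10 mol%), Cy2NMe, 1,4-dioxane, 70 °C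
Reagents that add atoms: none
Why: Mizoroki–Heck arylation of a β-alkoxy acrylate: the arylpalladium bromide should add from the exo face with aryl to the oxygen-bearing C3 and palladium to C4, and after face exchange through the oxygen-bound palladium enolate the C3 hydrogen is eliminated, restoring the conjugated enol ether. The only other β-hydrogen is on C5, a fusion carbon of the oxetane, where elimination would give a highly strained bridgehead alkene; no stereocentre is made or lost.

Step 6
Reactants: 9 3-aryl oxetane ester
Product: 10 8-phenylmenthyl (1R,3S,4R,5R,6S)-6-(4-acetoxy-3,5-dimethoxyphenyl)-3-(3,4-diacetoxyphenyl)-2,7-dioxabicyclo[3.2.0]heptane-4-carboxylate (3-aryl and 4-ester endo)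
Conditions: H2 (4 bar), 5% Rh/Al2O3, EtOAc, rt
Reagents that add atoms: none
Why: Heterogeneous syn hydrogenation from the open exo face (the oxetane blocks the endo face) should place both new hydrogens cis to H1 and H5, so the aryl group and the ester end up endo, which are the C8 and C1 configurations of the target. Rhodium on alumina is chosen because it has little tendency to cleave the strained benzylic C–O bond of the oxetane, which palladium would attack.

Step 7
Reactants: 10 saturated oxetane acetal
Product: 13 (3S,3aS,6S,6aR)-3-(4-acetoxy-3,5-dimethoxyphenyl)-6-(3,4-diacetoxyphenyl)tetrahydro-1H,3H-furo[3,4-c]furan-1-one, via triethylsilyl ether 11 (not isolated), via hydroxy ester 12 (not isolated)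
Conditions: Et3SiH, Et3SiOTf (cat.), CH2Cl2, −78 °C; then p-TsOH·H2O (cat.), PhMe, 50 °C
Reagents that add atoms: none
Why: Ionic reduction of a bicyclic acetal followed by acid-catalysed lactonisation: the silyl triflate ionises the strained acetal C–O bond of the oxetane, the tetrahydrofuranyl oxocarbenium ion takes hydride from the silane, and the oxetane oxygen leaves as its silyl ether. Acid then removes the silyl group and the hydroxyl closes the γ-lactone onto the cis ester, releasing the auxiliary. Because the enol ether was saturated in step 6 the cation cannot aromatise, and the carbinol C–O bond is never broken, so C4 is retained.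

Step 8
Reactants: 13 triacetyl lactone
Product: 14 (3S,3aS,6S,6aR)-6-(3,4-dihydroxyphenyl)-3-(4-hydroxy-3,5-dimethoxyphenyl)tetrahydro-1H,3H-furo[3,4-c]furan-1-one (CNP0224550.1)
Conditions: NH4OAc, MeOH–H2O (4:1), rt, Ar
Reagents that add atoms: none
Why: Ammonium acetate-promoted methanolysis of aryl acetates near neutral pH; it avoids phenoxide formation, which would permit quinone-methide epimerisation at C4 or C8 and retro-oxa-Michael opening, and should leave the lactone intact.

Compound list

1 | syringaldehyde (4-hydroxy-3,5-dimethoxybenzaldehyde) | COc1cc(C=O)cc(OC)c1O | starting material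
2 | 4-formyl-2,6-dimethoxyphenyl acetate | COc1cc(C=O)cc(OC)c1OC(C)=O | intermediate
3 | furan-3-carboxylic acid | OC(=O)c1ccoc1 | starting material
4 | 8-phenylmenthol, 5-methyl-2-(2-phenylpropan-2-yl)cyclohexan-1-ol (one enantiomer; auxiliary stereocentres left unspecified in the SMILES of 4 and its esters) | CC1CCC(C(C1)O)C(C)(C)c1ccccc1 | starting material
5 | 8-phenylmenthyl furan-3-carboxylate | CC1CCC(C(C1)OC(=O)c1ccoc1)C(C)(C)c1ccccc1 | intermediate
6 | 8-phenylmenthyl (1S,5R,6S)-6-(4-acetoxy-3,5-dimethoxyphenyl)-2,7-dioxabicyclo[3.2.0]hept-3-ene-4-carboxylate | CC1CCC(C(C1)OC(=O)C1=CO[C@H]2O[C@H](c3cc(OC)c(OC(C)=O)c(OC)c3)[C@@H]12)C(C)(C)c1ccccc1 | intermediate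
7 | 4-bromobenzene-1,2-diol | Oc1ccc(Br)cc1O | starting material
8 | 4-bromo-1,2-phenylene diacetate | CC(=O)Oc1ccc(Br)cc1OC(C)=O | intermediate
9 | 8-phenylmenthyl (1R,5R,6S)-6-(4-acetoxy-3,5-dimethoxyphenyl)-3-(3,4-diacetoxyphenyl)-2,7-dioxabicyclo[3.2.0]hept-3-ene-4-carboxylate | CC1CCC(C(C1)OC(=O)C1=C(c2ccc(OC(C)=O)c(OC(C)=O)c2)O[C@H]2O[C@H](c3cc(OC)c(OC(C)=O)c(OC)c3)[C@@H]12)C(C)(C)c1ccccc1 | intermediate
10 | 8-phenylmenthyl (1R,3S,4R,5R,6S)-6-(4-acetoxy-3,5-dimethoxyphenyl)-3-(3,4-diacetoxyphenyl)-2,7-dioxabicyclo[3.2.0]heptane-4-carboxylate | CC1CCC(C(C1)OC(=O)[C@H]1[C@@H](c2ccc(OC(C)=O)c(OC(C)=O)c2)O[C@H]2O[C@H](c3cc(OC)c(OC(C)=O)c(OC)c3)[C@@H]12)C(C)(C)c1ccccc1 | intermediate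
11 | 8-phenylmenthyl (2S,3R,4S)-4-[(S)-(4-acetoxy-3,5-dimethoxyphenyl)(triethylsilyloxy)methyl]-2-(3,4-diacetoxyphenyl)oxolane-3-carboxylate (formed in step 7, not isolated) | CC1CCC(C(C1)OC(=O)[C@H]1[C@@H](c2ccc(OC(C)=O)c(OC(C)=O)c2)OC[C@H]1[C@H](O[Si](CC)(CC)CC)c1cc(OC)c(OC(C)=O)c(OC)c1)C(C)(C)c1ccccc1 | intermediate
12 | 8-phenylmenthyl (2S,3R,4S)-4-[(S)-(4-acetoxy-3,5-dimethoxyphenyl)(hydroxy)methyl]-2-(3,4-diacetoxyphenyl)oxolane-3-carboxylate (formed in step 7, not isolated) | CC1CCC(C(C1)OC(=O)[C@H]1[C@@H](c2ccc(OC(C)=O)c(OC(C)=O)c2)OC[C@H]1[C@H](O)c1cc(OC)c(OC(C)=O)c(OC)c1)C(C)(C)c1ccccc1 | intermediate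
13 | (3S,3aS,6S,6aR)-3-(4-acetoxy-3,5-dimethoxyphenyl)-6-(3,4-diacetoxyphenyl)tetrahydro-1H,3H-furo[3,4-c]furan-1-one | COc1cc([C@H]2OC(=O)[C@@H]3[C@H]2CO[C@@H]3c2ccc(OC(C)=O)c(OC(C)=O)c2)cc(OC)c1OC(C)=O | intermediate
14 | (3S,3aS,6S,6aR)-6-(3,4-dihydroxyphenyl)-3-(4-hydroxy-3,5-dimethoxyphenyl)tetrahydro-1H,3H-furo[3,4-c]furan-1-one (CNP0224550.1) | COc1cc([C@H]2OC(=O)[C@@H]3[C@H]2CO[C@@H]3c2ccc(O)c(O)c2)cc(OC)c1O | target

Total: 8 steps. Longest linear sequence: 6 steps (step 1 or 2, then steps 3, 5, 6, 7 and 8).

Least certain steps

Step 3 (key step, proposed new method). The most likely failure is poor discrimination between the furan faces: the furoate can rotate about its ring–carbonyl bond, the two rotamers present opposite faces, and only one lies under the phenyl shield. A second failure is slow addition to the electron-poor furan, so that pinacol-type coupling and hydrogen abstraction consume the triplet aldehyde. Separation of diastereomers at 6 answers the first but not the second. The fallback uses known chemistry and runs from 1 to 14. Silylation of 1 (TBSCl, imidazole) gives 4-(tert-butyldimethylsilyloxy)-3,5-dimethoxybenzaldehyde F1. Carbene-catalysed homoenolate annulation of F1 with (E)-4-(tert-butyldimethylsilyloxy)but-2-enal F2 (chiral aminoindanol-derived N-mesityl triazolium tetrafluoroborate, DBU, THF; catalyst enantiomer chosen for the 4S,5S series) gives the cis lactone F3. Deprotonation with LiN(SiMe3)2 and C-acylation with 3,4-bis(tert-butyldimethylsilyloxy)benzoyl chloride F4 gives the 3-aroyl lactone F5. CSA in MeOH frees the primary hydroxyl, which closes onto the ketone, and Et3SiH/BF3·OEt2 reduces the hemiketal from the convex face to the tris-silyl ether F6 with the catechol ring endo. Bu4NF buffered with AcOH then gives 14.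

Step 5. The most likely failure is stalling of the catalytic cycle, or reductive capture of the alkylpalladium intermediate by the amine. After syn addition the C3 hydrogen is anti to palladium, and elimination needs face exchange through the palladium enolate to the crowded endo side. Opening of the acetal at 70 °C is a lesser concern. The fallback runs from 5 and 8 to 9. Direct C2–H arylation of the furoate (Pd(PPh3)4, KOAc, toluene, 110 °C, the C2-selective mode of 3-furoates) gives 8-phenylmenthyl 2-(3,4-diacetoxyphenyl)furan-3-carboxylate F7. F7 (the enantiomer giving the 1R,5R,6S adduct) is irradiated with 2 as in step 3 and should give 9 directly. The cost is a furan chromophore that may quench the aldehyde triplet.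

Step 6. The most likely failure is slow reduction of the hindered tetrasubstituted alkene, so that hydrogenolysis of the strained benzylic C–O bond or saturation of an aryl ring competes. Saturation of the auxiliary phenyl ring would not affect 14. The fallback runs from 9 to 11 and opens the oxetane first. Et3SiH in large excess with Et3SiOTf at −78 °C gives the dihydrofuran silyl ether F8; H2 over 10% Pd/C in EtOAc, now without a strained ring, reduces it anti to the C4 side chain to give 11, which is lactonised as in step 7. This order is second choice because the cation formed from 9 can aromatise.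

Step 7. The most likely failure is loss of the C5 proton from the oxocarbenium ion, with epimerisation on reprotonation, or slow lactonisation onto the hindered ester, during which acid begins to cleave acetates. The fallback runs from 10 to 13 and separates the two events. Dilute aqueous HCl in THF hydrolyses the acetal to the C6 lactol, and p-TsOH in toluene closes the lactone with release of the auxiliary, giving the lactol lactone F9. Et3SiH/BF3·OEt2 at −78 °C then reduces the lactol to 13.

## Further compounds

F1 | step 3 | 4-(tert-butyldimethylsilyloxy)-3,5-dimethoxybenzaldehyde | COc1cc(C=O)cc(OC)c1O[Si](C)(C)C(C)(C)C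
F2 | step 3 | (E)-4-(tert-butyldimethylsilyloxy)but-2-enal | CC(C)(C)[Si](C)(C)OC/C=C/C=O
F3 | step 3 | (4S,5S)-4-[(tert-butyldimethylsilyloxy)methyl]-5-[4-(tert-butyldimethylsilyloxy)-3,5-dimethoxyphenyl]dihydrofuran-2(3H)-one | COc1cc([C@H]2OC(=O)C[C@H]2CO[Si](C)(C)C(C)(C)C)cc(OC)c1O[Si](C)(C)C(C)(C)C
F4 | step 3 | 3,4-bis(tert-butyldimethylsilyloxy)benzoyl chloride | CC(C)(C)[Si](C)(C)Oc1ccc(C(Cl)=O)cc1O[Si](C)(C)C(C)(C)C
F5 | step 3 | (4S,5S)-3-[3,4-bis(tert-butyldimethylsilyloxy)benzoyl]-4-[(tert-butyldimethylsilyloxy)methyl]-5-[4-(tert-butyldimethylsilyloxy)-3,5-dimethoxyphenyl]dihydrofuran-2(3H)-one (C3 epimers) | COc1cc([C@H]2OC(=O)C(C(=O)c3ccc(O[Si](C)(C)C(C)(C)C)c(O[Si](C)(C)C(C)(C)C)c3)[C@H]2CO[Si](C)(C)C(C)(C)C)cc(OC)c1O[Si](C)(C)C(C)(C)C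
F6 | step 3 | tris(tert-butyldimethylsilyl) ether of 14 | COc1cc([C@H]2OC(=O)[C@@H]3[C@H]2CO[C@@H]3c2ccc(O[Si](C)(C)C(C)(C)C)c(O[Si](C)(C)C(C)(C)C)c2)cc(OC)c1O[Si](C)(C)C(C)(C)C
F7 | step 5 | 8-phenylmenthyl 2-(3,4-diacetoxyphenyl)furan-3-carboxylate | CC1CCC(C(C1)OC(=O)c1ccoc1-c1ccc(OC(C)=O)c(OC(C)=O)c1)C(C)(C)c1ccccc1
F8 | step 6 | 8-phenylmenthyl (4S)-4-[(S)-(4-acetoxy-3,5-dimethoxyphenyl)(triethylsilyloxy)methyl]-2-(3,4-diacetoxyphenyl)-4,5-dihydrofuran-3-carboxylate | CC1CCC(C(C1)OC(=O)C1=C(c2ccc(OC(C)=O)c(OC(C)=O)c2)OC[C@H]1[C@H](O[Si](CC)(CC)CC)c1cc(OC)c(OC(C)=O)c(OC)c1)C(C)(C)c1ccccc1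
F9 | step 7 | C6 lactol of 13 (6-hydroxy derivative in the target numbering, anomeric mixture) | COc1cc([C@H]2OC(=O)[C@@H]3[C@H]2C(O)O[C@@H]3c2ccc(OC(C)=O)c(OC(C)=O)c2)cc(OC)c1OC(C)=O
A1 | alternative 1 | (1S,2S)-2-{[3,4-bis(tert-butyldimethylsilyloxy)phenyl]ethynyl}-1-[4-(tert-butyldimethylsilyloxy)-3,5-dimethoxyphenyl]propane-1,3-diol | COc1cc([C@@H](O)[C@H](CO)C#Cc2ccc(O[Si](C)(C)C(C)(C)C)c(O[Si](C)(C)C(C)(C)C)c2)cc(OC)c1O[Si](C)(C)C(C)(C)C
A2 | alternative 1 | tris(tert-butyldimethylsilyl) ether of the C1=C8 enol ether lactone corresponding to 14 | COc1cc([C@H]2OC(=O)C3=C(c4ccc(O[Si](C)(C)C(C)(C)C)c(O[Si](C)(C)C(C)(C)C)c4)OC[C@@H]23)cc(OC)c1O[Si](C)(C)C(C)(C)C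
A3 | alternative 2 | (E)-4-(tert-butyldimethylsilyloxy)but-2-enal | CC(C)(C)[Si](C)(C)OC/C=C/C=O
A4 | alternative 2 | 4-(tert-butyldimethylsilyloxy)-3,5-dimethoxybenzaldehyde | COc1cc(C=O)cc(OC)c1O[Si](C)(C)C(C)(C)C
A5 | alternative 2 | (4S,5S)-4-[(tert-butyldimethylsilyloxy)methyl]-5-[4-(tert-butyldimethylsilyloxy)-3,5-dimethoxyphenyl]dihydrofuran-2(3H)-one | COc1cc([C@H]2OC(=O)C[C@H]2CO[Si](C)(C)C(C)(C)C)cc(OC)c1O[Si](C)(C)C(C)(C)C
A6 | alternative 3 | (S)-1-(4-acetoxy-3,5-dimethoxyphenyl)prop-2-yn-1-yl 3-(3,4-diacetoxyphenyl)-3-oxopropanoate | COc1cc([C@H](C#C)OC(=O)CC(=O)c2ccc(OC(C)=O)c(OC(C)=O)c2)cc(OC)c1OC(C)=O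
A7 | alternative 3 | 3-(4-acetoxy-3,5-dimethoxyphenyl)-6-(3,4-diacetoxyphenyl)furo[3,4-c]furan-1(3H)-one, C3 configured as C4 of 14 | COc1cc([C@H]2OC(=O)c3c2coc3-c2ccc(OC(C)=O)c(OC(C)=O)c2)cc(OC)c1OC(C)=O
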